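**Plan**

Retrosynthesis: the C6–CH2 bond of the prenyl group goes back to a 5-O-(1,1-dimethylallyl) ether (retro-Claisen); then O1–C2 of ring C is cut to a 2'-hydroxychalcone; then the enone C=C to an acetophenone and 3,4,5-trimethoxybenzaldehyde; then the tertiary ether C–O to a symmetrical diphenol.
Forward: ring A is bought complete and one of its two equivalent phenols is capped as the tertiary allyl ether; the C3 chain and ring B are joined by aldol condensation; ring C is closed; the prenyl group then moves from O5 to C6.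
Enabling feature: C2 is the β-carbon of the C4 ketone and O1 sits on C8a, ortho to the acyl-bearing C4a, so O1–C2 is an oxa-conjugate addition; C6 is ortho to O5, and O5 is the other ortho oxygen of the same aroyl ring.
One group on O5 therefore decides which oxygen closes ring C (6- versus 8-prenyl series) and later delivers the prenyl group to C6 while freeing the 5-OH.
Stereochemistry: C2 (S), the only stereocentre, is set during ring closure by a chiral bifunctional catalyst and is not touched afterwards.

Key step: step 4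

Assumption: compounds 1, 2 and 5 are commercial and are used as bought.

**Route**

Step 1
Reactants: 1 1-(2,6-dihydroxy-4-methoxyphenyl)ethan-1-one; 2 3-chloro-3-methylbut-1-yne
Product: 3 1-[2-hydroxy-4-methoxy-6-(2-methylbut-3-yn-2-yloxy)phenyl]ethan-1-one
Conditions: K2CO3, KI (cat.), CuI (cat.), acetone, 50 °C
Reagents that add atoms: none
Why: Copper-catalysed propargylic substitution (copper acetylide, loss of chloride, capture of the resulting allenylidene at the tertiary carbon) should etherify the hydroxyl that is not hydrogen-bonded to the acetyl C=O, and the remaining chelated hydroxyl should resist a second alkylation.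

Step 2
Reactants: 3 1-[2-hydroxy-4-methoxy-6-(2-methylbut-3-yn-2-yloxy)phenyl]ethan-1-one
Product: 4 1-[2-hydroxy-4-methoxy-6-(2-methylbut-3-en-2-yloxy)phenyl]ethan-1-one
Conditions: H2 (1 atm), Pd/CaCO3 poisoned with Pb(OAc)2, quinoline, EtOAc, rt
Reagents that add atoms: none
Why: Lindlar semihydrogenation should add one equivalent of H2 to the terminal alkyne on the poisoned palladium surface and stop at the alkene, with the aryl ketone and the ether inert.

Step 3
Reactants: 4 1-[2-hydroxy-4-methoxy-6-(2-methylbut-3-en-2-yloxy)phenyl]ethan-1-one; 5 3,4,5-trimethoxybenzaldehyde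
Product: 7 (E)-1-[2-hydroxy-4-methoxy-6-(2-methylbut-3-en-2-yloxy)phenyl]-3-(3,4,5-trimethoxyphenyl)prop-2-en-1-one, via racemic aldol adduct 6 (not isolated)
Conditions: KOH, EtOH, 0 °C to rt
Reagents that add atoms: none
Why: Claisen–Schmidt condensation: the ketone enolate adds to the non-enolisable aldehyde and adduct 6 loses water by an E1cB path to the conjugated E-enone, which in strong base should rest as its open phenoxide while the base-stable tertiary allyl ether survives at room temperature.

Step 4
Reactants: 7 (E)-1-[2-hydroxy-4-methoxy-6-(2-methylbut-3-en-2-yloxy)phenyl]-3-(3,4,5-trimethoxyphenyl)prop-2-en-1-one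
Product: 8 (2S)-7-methoxy-5-(2-methylbut-3-en-2-yloxy)-2-(3,4,5-trimethoxyphenyl)-2,3-dihydro-4H-chromen-4-one
Conditions: N-[3,5-bis(trifluoromethyl)phenyl]-N'-(6'-methoxycinchonan-9-yl)thiourea of the 9-epi-quinidine or 9-epi-quinine series (10 mol%; the pseudoenantiomer that gives the 2S flavanone), PhMe, −20 to 0 °C; silica plug
Reagents that add atoms: none
Why: The quinuclidine nitrogen of the catalyst takes the proton of the only free phenol while the thiourea N–H pair hydrogen-bonds the enone C=O, so that the phenoxide oxygen adds to the β-carbon and the proton is returned to C3 (intramolecular oxa-Michael addition). The closest known reaction type is the cinchona-thiourea-catalysed enantioselective cyclisation of 2'-hydroxychalcones and of their alkylidene β-ketoester analogues to flavanones. Ring C closes in the 6-endo-trig mode. C2 is set by the catalyst alone: the chiral ion pair should expose the Si face of the β-carbon to the oxygen, which gives 2S, and the alkaloid series is chosen so that it does. The step needs site selectivity between the two ortho oxygens of ring A, secured because the second one is tied up as the tertiary allyl ether so that only the 6-prenyl series can follow, and kinetic control over the reversible retro-addition, for which low temperature, a non-polar solvent and removal of the catalyst on silica once the chalcone is consumed should serve. The basic catalyst and a temperature far below that of the [3,3] shift leave the acid- and heat-sensitive ether untouched.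

Step 5
Reactants: 8 (2S)-7-methoxy-5-(2-methylbut-3-en-2-yloxy)-2-(3,4,5-trimethoxyphenyl)-2,3-dihydro-4H-chromen-4-one
Product: 10 artoflavanone (2S)-5-hydroxy-7-methoxy-6-(3-methylbut-2-en-1-yl)-2-(3,4,5-trimethoxyphenyl)-2,3-dihydro-4H-chromen-4-one, via ortho-dienone tautomer 9 (not isolated)
Conditions: PhMe, 110 °C
Reagents that add atoms: none
Why: Aromatic Claisen rearrangement: the [3,3] shift of the 1,1-dimethylallyl ether can end only at C6 (the other ortho carbon, C4a, is quaternary), turns the allyl unit end for end into the 3-methylbut-2-enyl group, and tautomerisation of dienone 9 should give the chelated 5-OH phenol, while neutral base-free heating should leave C2 untouched.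

**Compound list**

1 | 1-(2,6-dihydroxy-4-methoxyphenyl)ethan-1-one | CC(=O)c1c(O)cc(OC)cc1O | starting material
2 | 3-chloro-3-methylbut-1-yne | CC(C)(Cl)C#C | starting material
3 | 1-[2-hydroxy-4-methoxy-6-(2-methylbut-3-yn-2-yloxy)phenyl]ethan-1-one | CC(=O)c1c(O)cc(OC)cc1OC(C)(C)C#C | intermediate
4 | 1-[2-hydroxy-4-methoxy-6-(2-methylbut-3-en-2-yloxy)phenyl]ethan-1-one | CC(=O)c1c(O)cc(OC)cc1OC(C)(C)C=C | intermediate
5 | 3,4,5-trimethoxybenzaldehyde | COc1cc(C=O)cc(OC)c1OC | starting material
6 | racemic 3-hydroxy-1-[2-hydroxy-4-methoxy-6-(2-methylbut-3-en-2-yloxy)phenyl]-3-(3,4,5-trimethoxyphenyl)propan-1-one (aldol adduct, not isolated) | COc1cc(O)c(C(=O)CC(O)c2cc(OC)c(OC)c(OC)c2)c(OC(C)(C)C=C)c1 | intermediate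
7 | (E)-1-[2-hydroxy-4-methoxy-6-(2-methylbut-3-en-2-yloxy)phenyl]-3-(3,4,5-trimethoxyphenyl)prop-2-en-1-one | COc1cc(O)c(C(=O)/C=C/c2cc(OC)c(OC)c(OC)c2)c(OC(C)(C)C=C)c1 | intermediate
8 | (2S)-7-methoxy-5-(2-methylbut-3-en-2-yloxy)-2-(3,4,5-trimethoxyphenyl)-2,3-dihydro-4H-chromen-4-one | COc1cc2c(c(OC(C)(C)C=C)c1)C(=O)C[C@@H](c1cc(OC)c(OC)c(OC)c1)O2 | intermediate
9 | (2S)-7-methoxy-6-(3-methylbut-2-en-1-yl)-2-(3,4,5-trimethoxyphenyl)-2,3-dihydrochromene-4,5(6H)-dione (ortho-dienone, not isolated, both C6 epimers) | COC1=CC2=C(C(=O)C1CC=C(C)C)C(=O)C[C@@H](c1cc(OC)c(OC)c(OC)c1)O2 | intermediate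
10 | artoflavanone, (2S)-5-hydroxy-7-methoxy-6-(3-methylbut-2-en-1-yl)-2-(3,4,5-trimethoxyphenyl)-2,3-dihydro-4H-chromen-4-one | COc1cc2c(c(O)c1CC=C(C)C)C(=O)C[C@@H](c1cc(OC)c(OC)c(OC)c1)O2 | target

**Count and risks**

Total steps: 5. Longest linear sequence: 5 steps (1 → 3 → 4 → 7 → 8 → 10).

Steps most likely to fail:

Step 4. The ring closure is reversible and the enone carries no second binding group. Facial discrimination may therefore be poor, or the enantiomeric purity may erode as the catalyst re-opens and re-closes ring C. The fallback replaces asymmetric induction by resolution; it sets out from 7 and comes back at 8. Ring closure without stereocontrol (NaOAc, EtOH, 50 °C) should give racemic 7-methoxy-5-(2-methylbut-3-en-2-yloxy)-2-(3,4,5-trimethoxyphenyl)-2,3-dihydro-4H-chromen-4-one F1. Kinetic resolution by asymmetric transfer hydrogenation (Cp*RhCl[(R,R)-TsDPEN] (cat.), HCO2H/Et3N, EtOAc, rt, stopped near half conversion) should reduce the 2R enantiomer, with hydride delivered trans to its aryl group, to (2R,4R)-7-methoxy-5-(2-methylbut-3-en-2-yloxy)-2-(3,4,5-trimethoxyphenyl)-3,4-dihydro-2H-chromen-4-ol F2. The unreacted 2S ketone 8 is separated by chromatography.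

Step 5. On heating, three processes may compete with the [3,3] shift: fragmentation of the tertiary allyl ether to isoprene and the free phenol, a second shift onward to C8, and thermal ring opening with loss of configuration at C2. The fallback carries out the rearrangement before the stereocentre exists and exchanges protecting groups; it sets out from 4 and comes back at 10.
- Silylation of the free phenol of 4 (TBSCl, imidazole, DMF) should give 1-[2-{[tert-butyl(dimethyl)silyl]oxy}-4-methoxy-6-(2-methylbut-3-en-2-yloxy)phenyl]ethan-1-one F3.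
- Heating (PhMe, 110 °C) should take this achiral ketone through the dienone 2-acetyl-3-{[tert-butyl(dimethyl)silyl]oxy}-5-methoxy-6-(3-methylbut-2-en-1-yl)cyclohexa-2,4-dien-1-one F4 to 1-[6-{[tert-butyl(dimethyl)silyl]oxy}-2-hydroxy-4-methoxy-3-(3-methylbut-2-en-1-yl)phenyl]ethan-1-one F5.
- Capping of the phenol just set free (MOMCl, iPr2NEt, CH2Cl2) should give 1-[6-{[tert-butyl(dimethyl)silyl]oxy}-4-methoxy-2-(methoxymethoxy)-3-(3-methylbut-2-en-1-yl)phenyl]ethan-1-one F6.
- TBAF (THF, 0 °C) should free the other phenol and give 1-[6-hydroxy-4-methoxy-2-(methoxymethoxy)-3-(3-methylbut-2-en-1-yl)phenyl]ethan-1-one F7.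
- Condensation with 5 (KOH, EtOH, rt) should pass through the aldol adduct 3-hydroxy-1-[6-hydroxy-4-methoxy-2-(methoxymethoxy)-3-(3-methylbut-2-en-1-yl)phenyl]-3-(3,4,5-trimethoxyphenyl)propan-1-one F8 to (E)-1-[6-hydroxy-4-methoxy-2-(methoxymethoxy)-3-(3-methylbut-2-en-1-yl)phenyl]-3-(3,4,5-trimethoxyphenyl)prop-2-en-1-one F9.
- The catalyst of step 4, as whichever pseudoenantiomer delivers the 2S product, should close ring C through the only free phenol to (2S)-7-methoxy-5-(methoxymethoxy)-6-(3-methylbut-2-en-1-yl)-2-(3,4,5-trimethoxyphenyl)-2,3-dihydro-4H-chromen-4-one F10.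
- Dilute HCl in MeOH (rt) should remove the acetal and give 10.

Step 1. The hindered, hydrogen-bonded phenol may etherify sluggishly, and propargyl-to-allenyl isomerisation or double alkylation may intervene. The fallback replaces propargylation and semihydrogenation by a direct allylic etherification; it sets out from 1 and comes back at 4, bypassing step 2. Decarboxylative Tsuji–Trost etherification (tert-butyl 2-methylbut-3-en-2-yl carbonate, Pd(PPh3)4 (cat.), THF, 0 °C) should let the phenoxide attack the substituted terminus of the 1,1-dimethylallyl palladium intermediate and give 4 directly. It makes no compound outside the list (F0).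

**Further compounds**

F1 | step 4 | racemic 7-methoxy-5-(2-methylbut-3-en-2-yloxy)-2-(3,4,5-trimethoxyphenyl)-2,3-dihydro-4H-chromen-4-one | COc1cc2c(c(OC(C)(C)C=C)c1)C(=O)CC(c1cc(OC)c(OC)c(OC)c1)O2
F2 | step 4 | (2R,4R)-7-methoxy-5-(2-methylbut-3-en-2-yloxy)-2-(3,4,5-trimethoxyphenyl)-3,4-dihydro-2H-chromen-4-ol | COc1cc2c(c(OC(C)(C)C=C)c1)[C@H](O)C[C@H](c1cc(OC)c(OC)c(OC)c1)O2
F3 | step 5 | 1-[2-{[tert-butyl(dimethyl)silyl]oxy}-4-methoxy-6-(2-methylbut-3-en-2-yloxy)phenyl]ethan-1-one | CC(=O)c1c(O[Si](C)(C)C(C)(C)C)cc(OC)cc1OC(C)(C)C=C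
F4 | step 5 | 2-acetyl-3-{[tert-butyl(dimethyl)silyl]oxy}-5-methoxy-6-(3-methylbut-2-en-1-yl)cyclohexa-2,4-dien-1-one | CC(=O)C1=C(O[Si](C)(C)C(C)(C)C)C=C(OC)C(CC=C(C)C)C1=O
F5 | step 5 | 1-[6-{[tert-butyl(dimethyl)silyl]oxy}-2-hydroxy-4-methoxy-3-(3-methylbut-2-en-1-yl)phenyl]ethan-1-one | CC(=O)c1c(O[Si](C)(C)C(C)(C)C)cc(OC)c(CC=C(C)C)c1O
F6 | step 5 | 1-[6-{[tert-butyl(dimethyl)silyl]oxy}-4-methoxy-2-(methoxymethoxy)-3-(3-methylbut-2-en-1-yl)phenyl]ethan-1-one | CC(=O)c1c(O[Si](C)(C)C(C)(C)C)cc(OC)c(CC=C(C)C)c1OCOC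
F7 | step 5 | 1-[6-hydroxy-4-methoxy-2-(methoxymethoxy)-3-(3-methylbut-2-en-1-yl)phenyl]ethan-1-one | CC(=O)c1c(O)cc(OC)c(CC=C(C)C)c1OCOC
F8 | step 5 | 3-hydroxy-1-[6-hydroxy-4-methoxy-2-(methoxymethoxy)-3-(3-methylbut-2-en-1-yl)phenyl]-3-(3,4,5-trimethoxyphenyl)propan-1-one | COCOc1c(CC=C(C)C)c(OC)cc(O)c1C(=O)CC(O)c1cc(OC)c(OC)c(OC)c1
F9 | step 5 | (E)-1-[6-hydroxy-4-methoxy-2-(methoxymethoxy)-3-(3-methylbut-2-en-1-yl)phenyl]-3-(3,4,5-trimethoxyphenyl)prop-2-en-1-one | COCOc1c(CC=C(C)C)c(OC)cc(O)c1C(=O)/C=C/c1cc(OC)c(OC)c(OC)c1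
F10 | step 5 | (2S)-7-methoxy-5-(methoxymethoxy)-6-(3-methylbut-2-en-1-yl)-2-(3,4,5-trimethoxyphenyl)-2,3-dihydro-4H-chromen-4-one | COCOc1c(CC=C(C)C)c(OC)cc2c1C(=O)C[C@@H](c1cc(OC)c(OC)c(OC)c1)O2
F0 | step 1 | none | none
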